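## Retrosynthetic overview
1. The epoxide is the last ring. It comes from outer-face epoxidation of the 4E-alkene of the finished carbocycle/butenolide.
2. C6–C7 and O6–C12 are made in one operation. An alkenyl-Cr(III) species from a (Z)-β-iodoacrylate adds to a C6 enal and the alkoxide lactonises, so the ten-membered ring and the butenolide form together.
3. The tetrasubstituted iodoacrylate (C7–I, C11–C13) comes from a three-component iodide/ynoate/formaldehyde coupling. The enal comes from direct oxidation of an allylic silyl ether.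
4. C8 is set by asymmetric addition of methyl propiolate to a C8 aldehyde. That aldehyde comes from an anti-Markovnikov Wacker oxidation of a syn-crotylation product, which sets C1 and C10.
5. The C1–C6/C15 aldehyde comes from geraniol by silylation and selective ozonolysis.

Assumption: germacrane numbering of the target (C1–C15, lactone C6–O–C12, C13 = CH2OAc) is used for all intermediates, and the catalyst antipodes named in steps 3 and 6 are taken to be those that attack the Re face of the aldehyde.

## Route

Step 1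
Reactants: 1 geraniol
Product: 2 geranyl tert-butyldimethylsilyl ether
Conditions: TBSCl, imidazole, CH2Cl2, 0 °C to rt
Reagents that add atoms: tert-butyldimethylsilyl chloride, CC(C)(C)[Si](C)(C)Cl
Why: Standard silylation (substitution at silicon) masks the C6 hydroxyl as an allylic silyl ether that is later turned directly into the enal, and no stereocentre is formed.

Step 2
Reactants: 2 geranyl tert-butyldimethylsilyl ether
Product: 3 (4E)-6-(tert-butyldimethylsilyloxy)-4-methylhex-4-enal
Conditions: O3 (1 equiv, Sudan Red 7B end point), CH2Cl2, −78 °C; then Me2S, −78 °C to rt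
Reagents that add atoms: ozone, [O-][O+]=O
Why: Chemoselective ozonolysis (Criegee mechanism) cleaves only the remote isopropylidene alkene, because it is more electron-rich than C4=C5, which is deactivated by its allylic C–O bond, and no stereocentre is formed.

Step 3
Reactants: 3 (4E)-6-(tert-butyldimethylsilyloxy)-4-methylhex-4-enal; 4 (Z)-crotylboronic acid pinacol ester
Product: 5 (2E,6S,7S)-1-(tert-butyldimethylsilyloxy)-3,7-dimethylnona-2,8-dien-6-ol (1S,10S in target numbering)
Conditions: (R)-TRIP (5 mol %), 4 Å MS, toluene, −30 °C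
Reagents that add atoms: (Z)-crotylboronic acid pinacol ester 4, C/C=C\CB1OC(C)(C)C(C)(C)O1
Why: Chiral-phosphoric-acid-catalysed crotylboration runs through a closed Zimmerman–Traxler chair, so the Z-crotyl geometry gives the syn C1-OH/C10-CH3 pair and the catalyst-bound boronate attacks the Re face of the aldehyde to give 1S,10S.

Step 4
Reactants: 5 (2E,6S,7S)-1-(tert-butyldimethylsilyloxy)-3,7-dimethylnona-2,8-dien-6-ol
Product: 6 (2E,6S,7S)-1-(tert-butyldimethylsilyloxy)-3,7-dimethylnona-2,8-dien-6-yl acetate
Conditions: Ac2O, pyridine, DMAP (cat.), CH2Cl2, rt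
Reagents that add atoms: acetic anhydride, CC(=O)OC(C)=O
Why: DMAP-catalysed acylation installs the C1 acetate of the target with retention, since only the O–H bond is broken.

Step 5
Reactants: 6 (2E,6S,7S)-1-(tert-butyldimethylsilyloxy)-3,7-dimethylnona-2,8-dien-6-yl acetate
Product: 7 (3S,4S,7E)-4-acetoxy-9-(tert-butyldimethylsilyloxy)-3,7-dimethylnon-7-enal
Conditions: PdCl2(PhCN)2 (12 mol %), CuCl2·2H2O (12 mol %), AgNO2 (6 mol %), t-BuOH/MeNO2 15:1, O2 (1 atm), rt
Reagents that add atoms: dioxygen, O=O
Why: The nitrite-co-catalysed aldehyde-selective (anti-Markovnikov) Wacker oxidation puts oxygen on the terminal carbon of the monosubstituted alkene (helped by the branched allylic carbon and the homoallylic acetate), leaves the trisubstituted C4=C5 alkene alone, and touches no stereocentre because C9 becomes CH2.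

Step 6
Reactants: 7 (3S,4S,7E)-4-acetoxy-9-(tert-butyldimethylsilyloxy)-3,7-dimethylnon-7-enal; 8 methyl propiolate
Product: 10 methyl (4S,6S,7S,10E)-7-acetoxy-12-(tert-butyldimethylsilyloxy)-6,10-dimethyl-4-(methacryloyloxy)dodec-10-en-2-ynoate, via methylzinc propargylic alkoxide 9 (not isolated)
Conditions: (R,R)-ProPhenol (20 mol %), Me2Zn (3 equiv), 8 (3 equiv), toluene, 4 °C; then methacrylic anhydride, DMAP, 0 °C to rt; aq NH4Cl
Reagents that add atoms: methyl propiolate 8, C#CC(=O)OC; methacrylic anhydride, C=C(C)C(=O)OC(=O)C(C)=C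
Why: In the dinuclear-zinc (ProPhenol) asymmetric alkynylation the zinc alkynylide is delivered under catalyst control to the Re face of the aldehyde to give 8S, and the zinc alkoxide is acylated in the same flask, which separates O8 (methacrylate) from the acetate positions.

Step 7
Reactants: 10 methyl (4S,6S,7S,10E)-7-acetoxy-12-(tert-butyldimethylsilyloxy)-6,10-dimethyl-4-(methacryloyloxy)dodec-10-en-2-ynoate; 11 formaldehyde (monomer, cracked from paraformaldehyde)
Product: 13 methyl (2Z,4S,6S,7S,10E)-7-acetoxy-2-(acetoxymethyl)-12-(tert-butyldimethylsilyloxy)-3-iodo-6,10-dimethyl-4-(methacryloyloxy)dodeca-2,10-dienoate, via iodomagnesium alkoxide 12 (not isolated)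
Conditions: MgI2 (1.5 equiv), CH2O (5 equiv, solution in CH2Cl2), CH2Cl2, −20 to 0 °C; then Ac2O, pyridine, DMAP, 0 °C
Reagents that add atoms: magnesium iodide, [Mg+2].[I-].[I-]; formaldehyde 11, C=O; acetic anhydride, CC(=O)OC(C)=O
Why: In this MgI2-promoted halo-aldol (β-iodo Morita–Baylis–Hillman) reaction iodide adds to C7 of the ynoate and the magnesium allenolate takes up formaldehyde at C11 anti to iodine (the same anti addition as in Z-selective hydroiodination of 2-alkynoates), which puts I cis to CO2Me, and the alkoxide is acetylated in the flask without creating a stereocentre.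

Step 8
Reactants: 13 methyl (2Z,4S,6S,7S,10E)-7-acetoxy-2-(acetoxymethyl)-12-(tert-butyldimethylsilyloxy)-3-iodo-6,10-dimethyl-4-(methacryloyloxy)dodeca-2,10-dienoate
Product: 14 methyl (2Z,4S,6S,7S,10E)-7-acetoxy-2-(acetoxymethyl)-3-iodo-6,10-dimethyl-4-(methacryloyloxy)-12-oxododeca-2,10-dienoate
Conditions: DDQ (1.5 equiv), CH2Cl2/pH 7 buffer 18:1, 0 °C to rt
Reagents that add atoms: none
Why: In this oxidative deprotection of an allylic silyl ether DDQ abstracts hydride from the electron-rich prenyl-type C6–H, water desilylates the resulting silyl oxocarbenium ion to give the E-enal directly, and the electron-poor allylic positions C8 and C13 do not react.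

Step 9
Reactants: 14 methyl (2Z,4S,6S,7S,10E)-7-acetoxy-2-(acetoxymethyl)-3-iodo-6,10-dimethyl-4-(methacryloyloxy)-12-oxododeca-2,10-dienoate
Product: 17 4,5-deepoxy-4,5-didehydroglaucolide K [(1S,4E,6R,8S,10S)-1,13-diacetoxy-8-(methacryloyloxy)germacra-4,7(11)-dien-6,12-olide], via alkenylchromium species 15 (not isolated), via macrocyclic chromium alkoxide 16 (not isolated)
Conditions: CrCl2 (10 equiv), NiCl2 (1 mol % of Cr), DMSO, rt, syringe-pump addition to 2 mM; aq work-up
Reagents that add atoms: none
Why: This is an intramolecular Nozaki–Hiyama–Kishi addition followed by lactonisation in the flask, in which Ni(0) inserts into the electron-poor C7–I bond faster than into the allylic esters, the ester-chelated alkenyl-Cr(III) keeps its geometry and adds 1,2 to the s-trans enal, and the C6 alkoxide, held cis to CO2Me, expels methoxide at once so that carbocycle and butenolide arise together; C6 is set by C8, because only attack on the Si face of the aldehyde lets C7 be a ring corner with H-8 eclipsing C7=C11 (least A1,3 strain against CH2OAc) and C5 and C9 on opposite faces of the alkenyl plane, and that rotamer also holds the C8–O bond orthogonal to C7–Cr, which slows β-elimination (6R here is the 6S of the target, a change of CIP priority only).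

Step 10
Reactants: 17 4,5-deepoxy-4,5-didehydroglaucolide K
Product: 18 glaucolide K (1S,4R,5R,6S,8S,10S)
Conditions: mCPBA (1.1 equiv), NaHCO3, CH2Cl2, 0 °C
Reagents that add atoms: 3-chloroperoxybenzoic acid, OOC(=O)c1cccc(Cl)c1
Why: In this Prilezhaev epoxidation C4=C5 is the only electron-rich alkene (methacrylate and butenolide are inert), and in the ten-membered ring it is reached only from its outer face, the one anti to C7 when H-6 eclipses the alkene to avoid A1,3 strain with C15, which gives the trans-(4R,5R)-epoxide as in related 6,12-germacranolides.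

## Compound list
1 | geraniol | CC(C)=CCC/C(C)=C/CO | starting material
2 | geranyl TBS ether | CC(C)=CCC/C(C)=C/CO[Si](C)(C)C(C)(C)C | intermediate
3 | (4E)-6-(TBSO)-4-methylhex-4-enal | O=CCC/C(C)=C/CO[Si](C)(C)C(C)(C)C | intermediate
4 | (Z)-crotylboronic acid pinacol ester | C/C=C\CB1OC(C)(C)C(C)(C)O1 | starting material
5 | syn homoallylic alcohol (1S,10S) | C=C[C@H](C)[C@@H](O)CC/C(C)=C/CO[Si](C)(C)C(C)(C)C | intermediate
6 | C1 acetate of 5 | C=C[C@H](C)[C@@H](OC(C)=O)CC/C(C)=C/CO[Si](C)(C)C(C)(C)C | intermediate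
7 | C8 aldehyde | O=CC[C@H](C)[C@@H](OC(C)=O)CC/C(C)=C/CO[Si](C)(C)C(C)(C)C | intermediate
8 | methyl propiolate | C#CC(=O)OC | starting material
9 | methylzinc alkoxide of the (8S)-propargylic alcohol | COC(=O)C#C[C@@H](O[Zn]C)C[C@H](C)[C@@H](OC(C)=O)CC/C(C)=C/CO[Si](C)(C)C(C)(C)C | intermediate
10 | (8S)-methacrylate ynoate | COC(=O)C#C[C@@H](OC(=O)C(C)=C)C[C@H](C)[C@@H](OC(C)=O)CC/C(C)=C/CO[Si](C)(C)C(C)(C)C | intermediate
11 | formaldehyde | C=O | starting material
12 | iodomagnesium alkoxide of the (Z)-β-iodo-α-(hydroxymethyl)acrylate | COC(=O)/C(CO[Mg]I)=C(\I)[C@@H](OC(=O)C(C)=C)C[C@H](C)[C@@H](OC(C)=O)CC/C(C)=C/CO[Si](C)(C)C(C)(C)C | intermediate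
13 | (Z)-β-iodo-α-(acetoxymethyl)acrylate, C6 TBS ether | COC(=O)/C(COC(C)=O)=C(\I)[C@@H](OC(=O)C(C)=C)C[C@H](C)[C@@H](OC(C)=O)CC/C(C)=C/CO[Si](C)(C)C(C)(C)C | intermediate
14 | iodoacrylate enal | COC(=O)/C(COC(C)=O)=C(\I)[C@@H](OC(=O)C(C)=C)C[C@H](C)[C@@H](OC(C)=O)CC/C(C)=C/C=O | intermediate
15 | alkenylchromium(III) enal | COC(=O)/C(COC(C)=O)=C(\[Cr](Cl)Cl)[C@@H](OC(=O)C(C)=C)C[C@H](C)[C@@H](OC(C)=O)CC/C(C)=C/C=O | intermediate
16 | macrocyclic C6 chromium(III) alkoxide | C=C(C)C(=O)O[C@H]1C[C@H](C)[C@@H](OC(C)=O)CC/C(C)=C/[C@@H](O[Cr](Cl)Cl)/C1=C(/COC(C)=O)C(=O)OC | intermediate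
17 | 4,5-deepoxy-4,5-didehydroglaucolide K | C=C(C)C(=O)O[C@H]1C[C@H](C)[C@@H](OC(C)=O)CC/C(C)=C/[C@H]2OC(=O)C(COC(C)=O)=C12 | intermediate
18 | glaucolide K | C=C(C)C(=O)O[C@H]1C[C@H](C)[C@@H](OC(C)=O)CC[C@@]2(C)O[C@@H]2[C@H]2OC(=O)C(COC(C)=O)=C12 | target

## Step count and risks
Total step count: 10. Longest linear sequence: 10.

**Step 9 (ring closure).** The alkenylchromium may lose the C8 methacrylate to give an allenoate, be protonated, or oligomerise before it reaches the weakly electrophilic enal. The C6 selectivity also rests on C8 alone. The fallback sets out from 13 and comes back at 18.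
- HF·pyridine in THF frees the allylic alcohol F1.
- Sharpless asymmetric epoxidation [Ti(OiPr)4, D-(−)-diethyl tartrate, TBHP, 4 Å MS, CH2Cl2, −20 °C] gives the (4R,5R)-epoxy alcohol F2 under reagent control.
- Dess–Martin periodinane gives the epoxy aldehyde F3.
- The Ni/Cr closure then runs through the alkenylchromium epoxy aldehyde F4 on a non-conjugated, much more electrophilic aldehyde whose sp3 carbons ease ring strain. C7 attacks anti to the epoxide C–O bond and gauche to C4, the only torsion a ten-membered ring tolerates next to a trans-epoxide. This reinforces the C8 control.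
- The epoxy chromium alkoxide F5 lactonises directly to 18, so step 10 is not needed.

**Step 7 (halo-aldol).** An internal, γ-branched ynoate may add iodide slowly. Monomeric formaldehyde polymerises on MgI2. The Z/E ratio or the allylic silyl ether may also suffer. The fallback sets out from 10 and comes back at 13, and replaces the aldol by a Mannich/displacement sequence.
- Eschenmoser's salt (CH2=NMe2+ I−, with catalytic MgI2, CH2Cl2, 0 °C) supplies both iodide and a non-polymerising C1 electrophile. It gives the (Z)-β-iodo-α-(dimethylaminomethyl)acrylate F6.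
- MeI gives the allylic trimethylammonium iodide F7.
- KOAc in DMF displaces trimethylamine at the primary allylic carbon (SN2) to give 13.

**Step 5 (aldehyde-selective Wacker).** Methyl ketone formation, alkene isomerisation or partial desilylation may lower the yield. The fallback sets out from 6 and comes back at 7.
- 9-BBN hydroborates only the terminal alkene to give the B-alkyl-9-BBN adduct F8.
- NaBO3·4H2O, which is mild enough for the acetate, gives the primary alcohol F9.
- Dess–Martin periodinane gives 7.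

## Further compounds
F1 | step 9 | C6 allylic alcohol from 13 | COC(=O)/C(COC(C)=O)=C(\I)[C@@H](OC(=O)C(C)=C)C[C@H](C)[C@@H](OC(C)=O)CC/C(C)=C/CO
F2 | step 9 | (4R,5R)-epoxy alcohol | COC(=O)/C(COC(C)=O)=C(\I)[C@@H](OC(=O)C(C)=C)C[C@H](C)[C@@H](OC(C)=O)CC[C@@]1(C)O[C@@H]1CO
F3 | step 9 | epoxy aldehyde | COC(=O)/C(COC(C)=O)=C(\I)[C@@H](OC(=O)C(C)=C)C[C@H](C)[C@@H](OC(C)=O)CC[C@@]1(C)O[C@@H]1C=O
F4 | step 9 | alkenylchromium(III) epoxy aldehyde | COC(=O)/C(COC(C)=O)=C(\[Cr](Cl)Cl)[C@@H](OC(=O)C(C)=C)C[C@H](C)[C@@H](OC(C)=O)CC[C@@]1(C)O[C@@H]1C=O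
F5 | step 9 | macrocyclic epoxy C6 chromium(III) alkoxide | C=C(C)C(=O)O[C@H]1C[C@H](C)[C@@H](OC(C)=O)CC[C@@]2(C)O[C@@H]2[C@@H](O[Cr](Cl)Cl)/C1=C(/COC(C)=O)C(=O)OC
F6 | step 7 | (Z)-β-iodo-α-(dimethylaminomethyl)acrylate | COC(=O)/C(CN(C)C)=C(\I)[C@@H](OC(=O)C(C)=C)C[C@H](C)[C@@H](OC(C)=O)CC/C(C)=C/CO[Si](C)(C)C(C)(C)C
F7 | step 7 | allylic trimethylammonium iodide | COC(=O)/C(C[N+](C)(C)C)=C(\I)[C@@H](OC(=O)C(C)=C)C[C@H](C)[C@@H](OC(C)=O)CC/C(C)=C/CO[Si](C)(C)C(C)(C)C.[I-]
F8 | step 5 | B-alkyl-9-BBN adduct of 6 | C1CCC2CCCC1B2CC[C@H](C)[C@@H](OC(C)=O)CC/C(C)=C/CO[Si](C)(C)C(C)(C)C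
F9 | step 5 | C8 primary alcohol | OCC[C@H](C)[C@@H](OC(C)=O)CC/C(C)=C/CO[Si](C)(C)C(C)(C)C
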